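**Retrosynthetic overview**

- Numbering: C1 = C(OH)CH2OBz, C7 = that CH2, C2 and C3 = CHOAc, C4=C5 = alkene, C6 = CHOH. The plan rests on the oxygens at C6, C1 and C2 lying on one face of the cyclohexene ring (C3–OAc on the other), so that a free C2–OH can deliver both new oxygens.
- Last disconnection: C1–O and C6–O, formed together by hydrogen-bond-directed syn-osmylation of the C1=C6 bond of a trans-2-hydroxy-3-acetoxy diene. The osmate ester is kept as C1/C6-diol protection so that only C2–OH is acetylated before reductive release.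
- Diene precursor: C7 benzoate and C1–C7 bond by Stille hydroxymethylation of the alkenyl bromide; C2 configuration by Mitsunobu inversion with chloroacetic acid (removable beside acetate and benzoate); C3 acetate by selective acylation of the distal hydroxyl.
- No ring is formed: the carbocycle and the C3–O stereocentre come intact from commercial bromobenzene cis-dihydrodiol; the only ring closed is the five-membered osmate ester.

Key step: step 6

Assumption: the commercial bromobenzene cis-dihydrodiol is the (1S,2S) enantiomer; the atom numbers C1–C7 defined above are used for all intermediates.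

**Route**

Step 1
Reactants: 1 (1S,2S)-3-bromocyclohexa-3,5-diene-1,2-diol
Product: 2 (1S,6S)-5-bromo-6-hydroxycyclohexa-2,4-dien-1-yl acetate (cis; acetate on the distal oxygen, O3)
Conditions: AcCl (1.05 equiv), 2,4,6-collidine, CH2Cl2, −78 °C
Reagents that add atoms: acetyl chloride, CC(=O)Cl
Why: Low-temperature O-acylation with an acyl chloride and a hindered pyridine should select the distal hydroxyl, since the proximal one is shielded by the neighbouring C–Br group (the same site preference bulky silyl chlorides show on this diol), and the cold, weakly basic medium suppresses cis-1,2-acyl migration; no stereocentre is touched.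

Step 2
Reactants: 2 (1S,6S)-5-bromo-6-hydroxycyclohexa-2,4-dien-1-yl acetate
Product: 4 (1R,6S)-6-acetoxy-2-bromocyclohexa-2,4-dien-1-yl 2-chloroacetate (trans), via alkoxyphosphonium chloroacetate 3 (not isolated)
Conditions: ClCH2CO2H (1.5 equiv), PPh3 (1.5 equiv), DIAD (1.5 equiv, added last), toluene, −20 → 0 °C
Reagents that add atoms: chloroacetic acid, OC(=O)CCl
Why: Mitsunobu reaction: the proximal allylic hydroxyl is activated as the alkoxyphosphonium ion and displaced in SN2 fashion by chloroacetate, which inverts C2 and sets the trans C2/C3 relation; the weakly basic carboxylate of a strong acid and the electron-withdrawing bromine at C1 are chosen to favour substitution over ionisation or E2 loss of H–C3.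

Step 3
Reactants: 4 (1R,6S)-6-acetoxy-2-bromocyclohexa-2,4-dien-1-yl 2-chloroacetate; 5 (tributylstannyl)methanol
Product: 6 (1S,6S)-6-acetoxy-2-(hydroxymethyl)cyclohexa-2,4-dien-1-yl 2-chloroacetate
Conditions: Pd2(dba)3 (2.5 mol%), P(2-furyl)3 (10 mol%), NMP, 50 °C, degassed
Reagents that add atoms: (tributylstannyl)methanol (compound 5), CCCC[Sn](CCCC)(CCCC)CO
Why: Stille coupling of the alkenyl bromide with the hydroxymethylstannane forms the C1–C7 bond on an sp2 carbon without touching a stereocentre, and a weakly ligated Pd(0) catalyst at moderate temperature should let oxidative addition and transmetalation outrun ionisation of the two allylic esters.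

Step 4
Reactants: 6 (1S,6S)-6-acetoxy-2-(hydroxymethyl)cyclohexa-2,4-dien-1-yl 2-chloroacetate; 7 benzoyl chloride
Product: 8 [(5S,6S)-5-acetoxy-6-(2-chloroacetoxy)cyclohexa-1,3-dien-1-yl]methyl benzoate
Conditions: BzCl (1.2 equiv), pyridine, CH2Cl2, 0 °C, directly on crude 6
Reagents that add atoms: benzoyl chloride (compound 7), O=C(Cl)c1ccccc1
Why: Benzoylation of the only free hydroxyl (primary, allylic) under cold pyridine conditions, run at once so that the neighbouring chloroacetyl group has no time to migrate to O7.

Step 5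
Reactants: 8 [(5S,6S)-5-acetoxy-6-(2-chloroacetoxy)cyclohexa-1,3-dien-1-yl]methyl benzoate
Product: 10 [(5S,6S)-5-acetoxy-6-hydroxycyclohexa-1,3-dien-1-yl]methyl benzoate (trans; key-step precursor, used at once), via isothiouronium chloride 9 (not isolated)
Conditions: thiourea (3 equiv), 2,6-lutidine (1.5 equiv), MeOH/CH2Cl2, 40 °C
Reagents that add atoms: none
Why: Chemoselective dechloroacetylation: thiourea is S-alkylated by the α-chloro ester and the isothiouronium nitrogen cyclises onto the ester carbonyl, releasing the C2 alcohol with retention, a pathway closed to the acetate and the benzoate and run near neutrality to avoid acetyl migration.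

Step 6
Reactants: 10 [(5S,6S)-5-acetoxy-6-hydroxycyclohexa-1,3-dien-1-yl]methyl benzoate
Product: 11 O1,O6-osmate(VI) ester (dioxo, TMEDA-chelated) of [(1S,2R,3S,6S)-3-acetoxy-1,2,6-trihydroxycyclohex-4-en-1-yl]methyl benzoate, i.e. the 2-O-deacetyl target with its new C1/C6 diol still bound to osmium and C2–OH free
Conditions: OsO4 (1.0 equiv), TMEDA (1.1 equiv), CH2Cl2, −78 °C; evaporation, short SiO2 column
Reagents that add atoms: osmium tetroxide, O=[Os](=O)(=O)=O; N,N,N′,N′-tetramethylethane-1,2-diamine, CN(C)CCN(C)C
Why: TMEDA makes the oxo ligands of OsO4 good hydrogen-bond acceptors, so the complex docks on C2–OH and undergoes suprafacial [3+2] cycloaddition to the adjacent C1=C6 bond, giving the chelated osmate(VI) ester; the closest known reaction type is the hydrogen-bond-directed OsO4–TMEDA dihydroxylation of cyclic allylic alcohols. The only ring closed is the five-membered C1–O–Os–O–C6 osmate ring, formed cis-fused in a concerted cycloaddition, and the carbocycle is untouched. C1 and C6 are the new stereocentres: their configuration is controlled by the C2 carbinol centre through the hydrogen bond (both oxygens arrive on the C2–OH face) and their mutual cis relation by the suprafacial addition. Facial selectivity (syn to C2–OH, against the usual anti attack of unligated OsO4) should be secured by non-coordinating CH2Cl2 at −78 °C, where the hydrogen bond is intact and C2–OH is the only donor in the molecule. Site selectivity (C1=C6 over C4=C5) should be secured because C1=C6 is the trisubstituted, more electron-rich alkene and is allylic to the donor, whereas C4=C5 is flanked by the acetate and only homoallylic to C2–OH. One equivalent of oxidant at low temperature should prevent a second osmylation.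

Step 7
Reactants: 11 O1,O6-osmate(VI)·TMEDA ester of the 2-O-deacetyl target
Product: 12 O1,O6-osmate(VI)·TMEDA ester of [(1S,2R,3S,6S)-2,3-diacetoxy-1,6-dihydroxycyclohex-4-en-1-yl]methyl benzoate
Conditions: Ac2O, pyridine, DMAP (cat.), CH2Cl2, 0 °C → rt
Reagents that add atoms: acetic anhydride, CC(=O)OC(C)=O
Why: DMAP-catalysed acetylation of the only free hydroxyl (C2–OH), while O1 and O6 stay bound in the chelated osmate ester, which is isolable, tolerates acylation chemistry and here acts as the diol protecting group that distinguishes C2–OH from C6–OH.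

Step 8
Reactants: 12 O1,O6-osmate(VI)·TMEDA ester of the target
Product: 13 [(1S,2R,3S,6S)-2,3-diacetoxy-1,6-dihydroxycyclohex-4-en-1-yl]methyl benzoate (route numbering; the target)
Conditions: aq Na2SO3/NaHSO3 buffer (pH 6–7), THF, 45 °C
Reagents that add atoms: none
Why: Reductive hydrolysis of the osmate(VI) ester by sulfite breaks only Os–O bonds, so the C1,C6-cis-diol is released with retention, and the near-neutral buffer should keep acetate and benzoate from hydrolysing or migrating.

**Compound list**

1 | (1S,2S)-3-bromocyclohexa-3,5-diene-1,2-diol | BrC1=CC=C[C@H](O)[C@@H]1O | starting material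
2 | (1S,6S)-5-bromo-6-hydroxycyclohexa-2,4-dien-1-yl acetate | BrC1=CC=C[C@H](OC(C)=O)[C@@H]1O | intermediate
3 | {[(1S,6S)-6-acetoxy-2-bromocyclohexa-2,4-dien-1-yl]oxy}triphenylphosphonium chloroacetate | BrC1=CC=C[C@H](OC(C)=O)[C@@H]1O[P+](c2ccccc2)(c3ccccc3)c4ccccc4.[O-]C(=O)CCl | intermediate (not isolated)
4 | (1R,6S)-6-acetoxy-2-bromocyclohexa-2,4-dien-1-yl 2-chloroacetate | BrC1=CC=C[C@H](OC(C)=O)[C@H]1OC(=O)CCl | intermediate
5 | (tributylstannyl)methanol | CCCC[Sn](CCCC)(CCCC)CO | starting material
6 | (1S,6S)-6-acetoxy-2-(hydroxymethyl)cyclohexa-2,4-dien-1-yl 2-chloroacetate | OCC1=CC=C[C@H](OC(C)=O)[C@H]1OC(=O)CCl | intermediate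
7 | benzoyl chloride | O=C(Cl)c1ccccc1 | starting material
8 | [(5S,6S)-5-acetoxy-6-(2-chloroacetoxy)cyclohexa-1,3-dien-1-yl]methyl benzoate | O=C(OCC1=CC=C[C@H](OC(C)=O)[C@H]1OC(=O)CCl)c2ccccc2 | intermediate
9 | [(5S,6S)-5-acetoxy-6-(2-carbamimidoylsulfanylacetoxy)cyclohexa-1,3-dien-1-yl]methyl benzoate hydrochloride (isothiouronium chloride) | O=C(OCC1=CC=C[C@H](OC(C)=O)[C@H]1OC(=O)CSC(N)=[NH2+])c2ccccc2.[Cl-] | intermediate (not isolated)
10 | [(5S,6S)-5-acetoxy-6-hydroxycyclohexa-1,3-dien-1-yl]methyl benzoate | O=C(OCC1=CC=C[C@H](OC(C)=O)[C@H]1O)c2ccccc2 | intermediate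
11 | O1,O6-osmate(VI) ester (dioxo, TMEDA chelate) of [(1S,2R,3S,6S)-3-acetoxy-1,2,6-trihydroxycyclohex-4-en-1-yl]methyl benzoate | CC(=O)O[C@H]1C=C[C@@H]2O[Os-2]3(=O)(=O)(O[C@]2(COC(=O)c4ccccc4)[C@@H]1O)[N+](C)(C)CC[N+]3(C)C | intermediate
12 | O1,O6-osmate(VI) ester (dioxo, TMEDA chelate) of [(1S,2R,3S,6S)-2,3-diacetoxy-1,6-dihydroxycyclohex-4-en-1-yl]methyl benzoate | CC(=O)O[C@H]1C=C[C@@H]2O[Os-2]3(=O)(=O)(O[C@]2(COC(=O)c4ccccc4)[C@@H]1OC(C)=O)[N+](C)(C)CC[N+]3(C)C | intermediate
13 | [(1S,2R,3S,6S)-2,3-diacetoxy-1,6-dihydroxycyclohex-4-en-1-yl]methyl benzoate | CC(=O)O[C@H]1C=C[C@H](O)[C@@](O)(COC(=O)c2ccccc2)[C@@H]1OC(C)=O | target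

Total step count: 8. Longest linear sequence: 8 steps (from 1).

**Steps most likely to fail**

Step 2 (Mitsunobu inversion on a cyclohexadienol). The activated C2–O group lies anti to H–C3, so E2 loss of H–C3 or ionisation to a cyclohexadienyl cation would aromatise the ring; SN2′ attack at C6 is a second leak. The fallback moves the inversion to a monoene and regenerates the diene afterwards. It sets out from 2. Diimide (potassium azodicarboxylate, AcOH, MeOH, 0 °C) should saturate only the disubstituted C4=C5 bond to give (1S,2S)-3-bromo-2-hydroxycyclohex-3-en-1-yl acetate F1. A Mitsunobu reaction with chloroacetic acid on this cyclohexenol, which cannot aromatise, should give (1R,6S)-6-acetoxy-2-bromocyclohex-2-en-1-yl 2-chloroacetate F2. Wohl–Ziegler bromination (NBS, AIBN, PhCF3, 80 °C) at the ring CH2 allylic to the bromoalkene should give (1R,6S)-6-acetoxy-2,4-dibromocyclohex-2-en-1-yl 2-chloroacetate F3 as C4 epimers. Dehydrobromination (LiCl, Li2CO3, DMF, 60 °C) should restore the C4=C5 bond and come back to the route at 4.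

Step 6 (directed osmylation). Osmium may add to the less hindered C4=C5 bond, or to C1=C6 from the face anti to C2–OH if the hydrogen bond is lost; over-oxidation of the second alkene is also possible. The fallback replaces hydrogen-bond delivery by covalent metal–alkoxide delivery followed by a double inversion. It sets out from 10. VO(acac)2/t-BuOOH (CH2Cl2, 0 °C), directed by the same C2–OH and confined to the allylic C1=C6 bond, should give the epoxy alcohol [3-acetoxy-2-hydroxy-7-oxabicyclo[4.1.0]hept-4-en-1-yl]methyl benzoate F4 (epoxide cis to C2–OH). Acetylation (Ac2O, pyridine) should give [2,3-diacetoxy-7-oxabicyclo[4.1.0]hept-4-en-1-yl]methyl benzoate F5. Pd(0)-catalysed opening of this vinyl epoxide with hydrogencarbonate as water surrogate (Pd2(dba)3, PPh3, NaHCO3, Et3B cat., CH2Cl2/H2O, rt) ionises allylic C6 with inversion and returns the O1-bound carbonate to C6 anti to palladium. The resulting net retention should give the C1,C6-cis-diol and come back to the route at 13.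

Step 3 (Stille coupling beside two allylic esters). Pd(0) may ionise the C2 chloroacetate or the C3 acetate, leading to ester loss and aromatisation; transmetalation of the hydroxymethylstannane may be slow; and the chloroacetyl group may migrate to the new primary hydroxyl. The fallback forms the C1–C7 bond before any ester is present. It sets out from 1. Acetonide formation (2,2-dimethoxypropane, TsOH cat., acetone, 0 °C) should give (3aS,7aS)-4-bromo-2,2-dimethyl-3a,7a-dihydro-1,3-benzodioxole F6. Stille coupling with 5 on this ester-free bromodiene should give [(3aR,7aS)-2,2-dimethyl-3a,7a-dihydro-1,3-benzodioxol-4-yl]methanol F7. Benzoylation with 7 should give [(3aR,7aS)-2,2-dimethyl-3a,7a-dihydro-1,3-benzodioxol-4-yl]methyl benzoate F8. Mild acetal hydrolysis (AcOH/THF/H2O, rt) should give [(5S,6R)-5,6-dihydroxycyclohexa-1,3-dien-1-yl]methyl benzoate F9. Distal acetylation as in step 1 should give [(5S,6R)-5-acetoxy-6-hydroxycyclohexa-1,3-dien-1-yl]methyl benzoate F10. Mitsunobu inversion with chloroacetic acid as in step 2 comes back to the route at 8.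

**Further compounds**

F1 | step 2 | (1S,2S)-3-bromo-2-hydroxycyclohex-3-en-1-yl acetate | BrC1=CCC[C@H](OC(C)=O)[C@@H]1O
F2 | step 2 | (1R,6S)-6-acetoxy-2-bromocyclohex-2-en-1-yl 2-chloroacetate | BrC1=CCC[C@H](OC(C)=O)[C@H]1OC(=O)CCl
F3 | step 2 | (1R,6S)-6-acetoxy-2,4-dibromocyclohex-2-en-1-yl 2-chloroacetate (C4 epimers) | BrC1=CC(Br)C[C@H](OC(C)=O)[C@H]1OC(=O)CCl
F4 | step 6 | [3-acetoxy-2-hydroxy-7-oxabicyclo[4.1.0]hept-4-en-1-yl]methyl benzoate, epoxide cis to C2–OH and trans to C3–OAc | CC(=O)O[C@H]1C=C[C@@H]2O[C@]2(COC(=O)c3ccccc3)[C@@H]1O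
F5 | step 6 | [2,3-diacetoxy-7-oxabicyclo[4.1.0]hept-4-en-1-yl]methyl benzoate, epoxide cis to C2–OAc and trans to C3–OAc | CC(=O)O[C@H]1C=C[C@@H]2O[C@]2(COC(=O)c3ccccc3)[C@@H]1OC(C)=O
F6 | step 3 | (3aS,7aS)-4-bromo-2,2-dimethyl-3a,7a-dihydro-1,3-benzodioxole | BrC1=CC=C[C@@H]2OC(C)(C)O[C@H]12
F7 | step 3 | [(3aR,7aS)-2,2-dimethyl-3a,7a-dihydro-1,3-benzodioxol-4-yl]methanol | OCC1=CC=C[C@@H]2OC(C)(C)O[C@H]12
F8 | step 3 | [(3aR,7aS)-2,2-dimethyl-3a,7a-dihydro-1,3-benzodioxol-4-yl]methyl benzoate | O=C(OCC1=CC=C[C@@H]2OC(C)(C)O[C@H]12)c3ccccc3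
F9 | step 3 | [(5S,6R)-5,6-dihydroxycyclohexa-1,3-dien-1-yl]methyl benzoate | O=C(OCC1=CC=C[C@H](O)[C@@H]1O)c2ccccc2
F10 | step 3 | [(5S,6R)-5-acetoxy-6-hydroxycyclohexa-1,3-dien-1-yl]methyl benzoate | O=C(OCC1=CC=C[C@H](OC(C)=O)[C@@H]1O)c2ccccc2
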